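**Retrosynthetic overview**
1. Target ⇒ benzyl-protected flavone (final hydrogenolysis) ⇒ chromone ring closed by acid cyclodehydration of a β-enaminone/1,3-diketone ⇐ N–O cleavage of a 3,5-diarylisoxazole.
2. Key step: the isoxazole ring forms by nitrile oxide + terminal alkyne 1,3-dipolar cycloaddition, joining the B-ring aldoxime (from the benzodioxane aldehyde) to an A-ring alkyne.
3. Benzodioxane aldehyde ⇐ DDQ benzylic C–H etherification of an aryl ether ⇐ Mitsunobu of 5-hydroxyvanillin with a secondary alcohol ⇐ Cu-catalysed ArMgBr opening of (R)-benzyl glycidyl ether, the only stereochemical input.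
4. Ring order: dioxane, then isoxazole, then pyranone (C ring).

Assumption: the Mitsunobu in Step 3 alkylates the more acidic 4-OH of 5-hydroxyvanillin (para to CHO), and the target is the trans-(2R,3R) dioxane as drawn.

---

**Step 1**
Reactants: 1 (4-bromo-2-methoxyphenol)
Product: 2 (1-(benzyloxy)-4-bromo-2-methoxybenzene)
Conditions: BnBr, K2CO3, acetone, reflux
Reagents that add atoms: benzyl bromide, BrCc1ccccc1
Why: Williamson O-benzylation of the phenol; it protects the guaiacyl OH and gives the aryl bromide for the Grignard.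

**Step 2**
Reactants: 2; 3 ((R)-benzyl glycidyl ether)
Product: 4 ((2R)-1-(benzyloxy)-3-[4-(benzyloxy)-3-methoxyphenyl]propan-2-ol)
Conditions: Mg, THF, 50 °C to make ArMgBr; then CuI (10 mol%), 3, THF, −20 °C → rt
Reagents that add atoms: none
Why: Cu-catalysed Grignard opening of a terminal epoxide occurs at the unhindered CH2 and leaves the carbinol stereocentre untouched, carrying the (R) configuration of 3 into 4.

**Step 3**
Reactants: 4; 5 (5-hydroxyvanillin, 3,4-dihydroxy-5-methoxybenzaldehyde)
Product: 6 (4-{[(2S)-1-(benzyloxy)-3-[4-(benzyloxy)-3-methoxyphenyl]propan-2-yl]oxy}-3-hydroxy-5-methoxybenzaldehyde)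
Conditions: PPh3, DIAD, THF, 0 °C → rt
Reagents that add atoms: none
Why: Mitsunobu etherification proceeds by SN2 with clean inversion at the secondary carbinol, which fixes the configuration of the future dioxane C–CH2OH carbon; the most acidic 4-OH reacts.

**Step 4**
Reactants: 6
Product: 7 ((2R,3R)-3-[4-(benzyloxy)-3-methoxyphenyl]-2-[(benzyloxy)methyl]-8-methoxy-2,3-dihydro-1,4-benzodioxine-6-carbaldehyde)
Conditions: DDQ (1.5 equiv), 4 Å MS, DCE, 60 °C
Reagents that add atoms: none
Why: DDQ removes hydride from the p-alkoxy-activated benzylic CH2 to give a benzylic cation, which the neighbouring phenol traps in a 6-membered ring closure (dehydrogenative etherification). The cation closes preferentially to the trans-diequatorial 2,3-product relative to the existing stereocentre, so the benzylic centre is controlled by it.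

**Step 5**
Reactants: 7
Product: 8 (aldoxime of 7)
Conditions: NH2OH·HCl, NaOAc, EtOH/H2O, rt
Reagents that add atoms: hydroxylamine, NO
Why: standard oxime condensation; the stereocentres are unaffected.

**Step 6**
Reactants: 9 (2,4,6-trihydroxybenzaldehyde)
Product: 10 (4,6-bis(benzyloxy)-2-hydroxybenzaldehyde)
Conditions: BnBr (2.0 equiv), K2CO3, acetone, reflux
Reagents that add atoms: benzyl bromide, BrCc1ccccc1
Why: the 4-OH is the most acidic and is alkylated first, then one of the two equivalent chelated OH groups; the other chelated OH, held by the aldehyde, stays free (Williamson).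

**Step 7**
Reactants: 10
Product: 11 (2-ethynyl-3,5-bis(benzyloxy)phenol)
Conditions: Bestmann–Ohira reagent, K2CO3, MeOH, rt
Reagents that add atoms: dimethyl (1-diazo-2-oxopropyl)phosphonate, COP(=O)(OC)C(=[N+]=[N-])C(C)=O
Why: Seyferth–Gilbert/Ohira–Bestmann homologation converts the aldehyde to a terminal alkyne under mild base, leaving the free phenol and benzyl ethers intact.

**Step 8**
Reactants: 8; 11
Product: 12 (5-[2-hydroxy-4,6-bis(benzyloxy)phenyl]-3-[(2R,3R)-benzodioxinyl]isoxazole)
Conditions: NCS, DMF, rt (hydroximoyl chloride); then 11, Et3N added slowly by syringe pump, CH2Cl2, 0 °C → rt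
Reagents that add atoms: none
Why: 1,3-dipolar cycloaddition of the in situ aryl nitrile oxide to the terminal aryl alkyne gives the 3,5-diarylisoxazole regioselectively, a masked 1,3-diketone, with no new stereocentres.

**Step 9**
Reactants: 12
Product: 13 ((Z)-3-amino-1-[2-hydroxy-4,6-bis(benzyloxy)phenyl]-3-[(2R,3R)-benzodioxinyl]prop-2-en-1-one)
Conditions: Mo(CO)6, MeCN/H2O (15:1), 80 °C
Reagents that add atoms: none
Why: Mo(CO)6 reductively cleaves the isoxazole N–O bond to the β-enaminone, leaving benzyl ethers, the dioxane and the phenol untouched.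

**Step 10**
Reactants: 13
Product: 14 (5,7-bis(benzyloxy)-2-{(2R,3R)-3-[4-(benzyloxy)-3-methoxyphenyl]-2-[(benzyloxy)methyl]-8-methoxy-2,3-dihydro-1,4-benzodioxin-6-yl}-4H-chromen-4-one)
Conditions: 10% aq. HCl, EtOH, 60 °C
Reagents that add atoms: none
Why: the phenol adds to the protonated enaminone carbon and NH3 is eliminated (cyclodehydration), closing the pyranone; any acid-induced benzylic epimerisation of the dioxane funnels to the thermodynamic trans isomer.

**Step 11**
Reactants: 14
Product: 15 (5'-methoxyhydnocarpin)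
Conditions: H2 (1 atm), 10% Pd/C, EtOAc/EtOH, rt
Reagents that add atoms: none (H2 adds only hydrogen)
Why: hydrogenolysis removes all four O-benzyl groups, including the primary CH2OBn, in one operation without touching the stereocentres.

---

**Compound list**

| No. | Name | SMILES | Role |
|---|---|---|---|
| 1 | 4-bromo-2-methoxyphenol | COc1cc(Br)ccc1O | starting material |
| 2 | 1-(benzyloxy)-4-bromo-2-methoxybenzene | COc1cc(Br)ccc1OCc1ccccc1 | intermediate |
| 3 | (R)-benzyl glycidyl ether | c1ccccc1COC[C@H]1CO1 | starting material |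
| 4 | (2R)-1-(benzyloxy)-3-[4-(benzyloxy)-3-methoxyphenyl]propan-2-ol | O[C@H](Cc1ccc(OCc2ccccc2)c(OC)c1)COCc1ccccc1 | intermediate |
| 5 | 5-hydroxyvanillin | O=Cc1cc(O)c(O)c(OC)c1 | starting material |
| 6 | Mitsunobu aryl ether (S) | O=Cc1cc(O)c(O[C@@H](Cc2ccc(OCc3ccccc3)c(OC)c2)COCc2ccccc2)c(OC)c1 | intermediate |
| 7 | trans-(2R,3R)-benzodioxane aldehyde | COc1cc([C@H]2Oc3cc(C=O)cc(OC)c3O[C@@H]2COCc2ccccc2)ccc1OCc1ccccc1 | intermediate |
| 8 | aldoxime of 7 | COc1cc([C@H]2Oc3cc(C=NO)cc(OC)c3O[C@@H]2COCc2ccccc2)ccc1OCc1ccccc1 | intermediate |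
| 9 | 2,4,6-trihydroxybenzaldehyde | O=Cc1c(O)cc(O)cc1O | starting material |
| 10 | 4,6-bis(benzyloxy)-2-hydroxybenzaldehyde | O=Cc1c(O)cc(OCc2ccccc2)cc1OCc1ccccc1 | intermediate |
| 11 | 2-ethynyl-3,5-bis(benzyloxy)phenol | C#Cc1c(O)cc(OCc2ccccc2)cc1OCc1ccccc1 | intermediate |
| 12 | 3,5-diarylisoxazole | COc1cc([C@H]2Oc3cc(-c4cc(-c5c(O)cc(OCc6ccccc6)cc5OCc7ccccc7)on4)cc(OC)c3O[C@@H]2COCc8ccccc8)ccc1OCc9ccccc9 | intermediate |
| 13 | β-enaminone | COc1cc([C@H]2Oc3cc(C(N)=CC(=O)c4c(O)cc(OCc5ccccc5)cc4OCc6ccccc6)cc(OC)c3O[C@@H]2COCc7ccccc7)ccc1OCc8ccccc8 | intermediate |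
| 14 | tetra-O-benzyl flavone | COc1cc([C@H]2Oc3cc(-c4cc(=O)c5c(OCc6ccccc6)cc(OCc6ccccc6)cc5o4)cc(OC)c3O[C@@H]2COCc7ccccc7)ccc1OCc8ccccc8 | intermediate |
| 15 | 5'-methoxyhydnocarpin | COc1cc([C@H]2Oc3cc(-c4cc(=O)c5c(O)cc(O)cc5o4)cc(OC)c3O[C@@H]2CO)ccc1O | target |

---

**Totals:** 11 steps in total; longest linear sequence 9 steps (1→2→4→6→7→8→12→13→14→15).

**Three steps most likely to fail**
1. **Step 4 (DDQ cyclisation).**
   - Risks: over-oxidation, or a cis/trans mixture.
   - Fallback: oxidise the benzylic CH2 of 6 to the ketone (DDQ, wet CH2Cl2), reduce with NaBH4, then close the ring by Lewis-acid-catalysed SN1 etherification (Sc(OTf)3) under thermodynamic trans control.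
2. **Step 3 (Mitsunobu).**
   - Risks: alkylation at the wrong phenol, or E2 elimination to the allylarene.
   - Fallback: use 5-bromovanillin, which has a single phenol, for the Mitsunobu with 4. Protect the CHO as its acetal, convert Ar–Br to Ar–OH by borylation/oxidation, deprotect, and continue to Step 4.
3. **Step 8 (nitrile oxide cycloaddition).**
   - Risks: furoxan dimerisation, ring chlorination by NCS, or reaction of the free phenol.
   - Fallback: skip Steps 5–10 and condense aldehyde 7 with 2-hydroxy-4,6-bis(benzyloxy)acetophenone (Claisen–Schmidt), cyclise the chalcone with I2/DMSO to give 14, then run Step 11.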